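All constants come from no measurement; the run is a simulation.

I ask how the complex with one exchanged divides between the capture agent and a second exchange, in three flasks that differ in their capture agent.

    complex with one exchanged + capture agent → trapped intermediate (k1 = 7.73 M⁻¹ s⁻¹)
    complex with one exchanged + incoming ligand → leaving ligand + complex with two exchanged (k2 = 9.96 M⁻¹ s⁻¹)
    complex with two exchanged + incoming ligand → leaving ligand + complex with three exchanged (k3 = 24.8 M⁻¹ s⁻¹)
    starting complex + incoming ligand → leaving ligand + complex with one exchanged (k4 = 10.6 M⁻¹ s⁻¹)

the same everywhere: starting complex 0.10 M; incoming ligand 0.130 M (fed, over 12 s); time 12 s

| flask | capture agent |
|---|---|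
| Friday's | 0.100 M |
| Saturday's | 0.200 M |
| Wednesday's | 0.400 M |

- which of the two there is more of at the end, Friday's (trapped intermediate / complex with two exchanged)
- which of the two there is more of at the end, Saturday's (trapped intermediate / complex with two exchanged)
- which of the two there is more of at the end, Wednesday's (trapped intermediate / complex with two exchanged)
- final complex with two exchanged, as a percentage of the starting complex charged, in Friday's
- final complex with two exchanged, as a percentage of the starting complex charged, in Saturday's
- final complex with two exchanged, as a percentage of the starting complex charged, in Wednesday's

Capture runs at its constant times c(capture agent), and the second exchange at its constant times c(incoming ligand). But the incoming ligand arrives gradually, at 0.0108 M s⁻¹. The starting complex uses up a ligand within 0.943 s, which is shorter than the dosing time. So I take that exchange as balanced against the feed, with the starting complex at its charge and the later exchanges left out, and my reckoning puts c(incoming ligand) at 0.0102 M.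

At this level, and with the capture agent at its charge, capture in Friday's runs 7.59 times as fast as the second exchange. This capture ratio, a selectivity factor, becomes 15.2 in Saturday's and 30.4 in Wednesday's. So my choice for the larger amount at the end is trapped intermediate in Friday's, trapped intermediate in Saturday's and trapped intermediate in Wednesday's.

I put the complex with one exchanged at the feed divided by its two exit rates, 0.0124 M in Friday's. The complex with two exchanged is made and drained by the same ligand, and at my level its drain takes 3.95 s, less than the time. So I put it at 0.402 of the complex with one exchanged. I commit to 4.97% in Friday's, 2.64% in Saturday's and 1.36% in Wednesday's.

The forecast names trapped intermediate, trapped intermediate and trapped intermediate, with 3.9%, 2.1% and 1.1%, saying “its yield falls roughly in half each time the capture agent doubles”. My yield for Friday's stands higher than the forecast's, and so do my yields for Saturday's and Wednesday's.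

The simulation gives trapped intermediate, trapped intermediate and trapped intermediate, with 3.94%, 1.84% and 0.823%.

Friday's ends with 56.7% trapped intermediate against 3.94% and 11.4% of the complexes with two and three exchanged, a read ratio of 3.70 beside my 7.59, which takes the capture agent at its charge. At the end of Friday's, 43% of that charge is left, and the incoming ligand stands at 0.0220 M, above my level. A neighbour of Wednesday's gets 0.033 M of incoming ligand, all else as in Wednesday's, so the same reckoning gives c(incoming ligand) of 0.00259 M and a capture ratio of 120. That neighbour ends with 28.0% trapped intermediate against 0.188% and 0.0808% of the complexes with two and three exchanged, a read ratio of 104, and 70.8% of its starting complex remains.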